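**Retrosynthetic overview**

1. Ring A is numbered C1 (O‑aryl), C2 (OMe), C3 (H), C4–C6 (Br). The strategy rests on the C6–Br bond next to the ether carbon C1 while C3 stays C–H: bromination of a 2‑aryloxyanisole would fill C3, ortho to the stronger donor OMe, before C6, so C6 is brought in together with its bromine as a CBr unit.
2. Target ⇒ 3‑bromo‑2‑(2,4‑dibromophenoxy)phenol, by removing C5–Br (bromination para to OMe), C4–Br (sterically directed C–H borylation, then bromodeboronation) and the O‑methyl group.
3. Key disconnection: bonds C5–C6 and C1–C6 of ring A ⇒ 2‑(2,4‑dibromophenoxy)cyclopent‑2‑en‑1‑one + bromoform; the five‑membered ring is expanded by one carbon to the arene.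
4. Enone ⇒ 2,3‑epoxycyclopentan‑1‑one + 2,4‑dibromophenol ⇒ cyclopent‑2‑en‑1‑one; the C1–O ether bond is made by SN2 at an sp3 carbon, so no hindered aryl coupling is needed.
5. Ring order: ring B is bought intact; the future ring A is carried as a cyclopentenone and becomes the benzene ring in the key step.

Key step: step 3

Remark: the ring A numbering above is also used for the five‑membered precursors (C1 = aryloxy carbon, C2 = carbonyl carbon, C5 = enone beta carbon). The target is achiral; 2, 4 and 7 are racemic and one enantiomer is written in their SMILES to fix the relative configuration.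

**Route**

Step 1
Reactants: 1 cyclopent‑2‑en‑1‑one
Product: 2 2,3‑epoxycyclopentan‑1‑one (6‑oxabicyclo[3.1.0]hexan‑2‑one), racemic, cis‑fused
Conditions: 30% aq H2O2, NaOH (cat.), MeOH, 0 °C
Reagents that add atoms: hydrogen peroxide, OO
Why: Weitz–Scheffer nucleophilic epoxidation (conjugate addition of hydroperoxide, then closure of the enolate onto oxygen with loss of hydroxide) is the standard epoxidation of an electron‑poor enone, and the two new stereocentres can only be cis on the fused three‑membered ring, the product being racemic.

Step 2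
Reactants: 2 2,3‑epoxycyclopentan‑1‑one; 3 2,4‑dibromophenol
Product: 5 2‑(2,4‑dibromophenoxy)cyclopent‑2‑en‑1‑one, via trans‑3‑hydroxy ketone 4 (not isolated)
Conditions: KH (0.2 equiv), THF/DMPU, 65 °C
Reagents that add atoms: none
Why: Opening of an alpha,beta‑epoxy ketone by a phenoxide at the carbonyl‑activated alpha carbon (SN2 with inversion, giving trans hydroxy ketone 4) followed by E1cB loss of water is the established access to 2‑aryloxy enones; the hydroxide released regenerates the phenoxide, so catalytic base suffices, and both stereocentres disappear in the dehydration.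

Step 3
Reactants: 5 2‑(2,4‑dibromophenoxy)cyclopent‑2‑en‑1‑one; 6 bromoform
Product: 8 3‑bromo‑2‑(2,4‑dibromophenoxy)phenol, via bicyclic dibromide 7 (not isolated)
Conditions: CHBr3 (1.2 equiv, slow addition), 50% aq NaOH, BnEt3NCl (5 mol%), toluene, 0 °C, then 40 °C; 1 M HCl work‑up
Reagents that add atoms: none
Why: Proposed new method: under liquid–liquid phase‑transfer conditions bromoform, a much stronger C–H acid than the CH2 groups of 5, is deprotonated first; the tribromomethyl anion adds to the enone beta carbon C5 and the enolate so formed displaces bromide from the CBr3 carbon through its alpha carbon C1 (3‑exo‑tet, Michael‑initiated ring closure) to give 7, whose C1 and C5 substituents are cis because a three‑membered ring cannot be trans‑fused to a five‑membered one. Hydroxide then enolises 7 toward C3, the endo bromide on C6 ionises with disrotatory two‑electron opening of the C1–C5 bond, and the six‑membered ring that results is an arenium ion that is sp3 at C4 and has the aryloxy‑bearing C1 para to it; loss of the C4 proton gives the phenoxide of 8, so both stereocentres of 7 vanish. The closest known reactions are the dihalocarbene ring expansions of cyclopentadienes and indenes to haloarenes, the cyclopropanation of alpha‑substituted Michael acceptors by trihalomethyl anions, and the base‑induced expansion of gem‑dibromocyclopropyl ketones to bromotropolones. The selectivity needed is insertion of the carbon between C1 and C5 and not between C2 and C3: the anion can bond only to the beta carbon and the enolate can close only from C1, direct addition of free dibromocarbene to the oxygen‑substituted C1=C5 bond leads to the same 7, and the wrong‑way insertion, which would need carbene attack on the dienolate of 5, is held back by the low temperature and the low standing concentration of that dienolate in the organic phase. Bromoform is limited to 1.2 equivalents and added slowly, and the sodium phenoxide leaves the toluene phase, so Reimer–Tiemann‑type attack of the carbene on the product should stay small.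

Step 4
Reactants: 8 3‑bromo‑2‑(2,4‑dibromophenoxy)phenol
Product: 9 1‑bromo‑2‑(2,4‑dibromophenoxy)‑3‑methoxybenzene
Conditions: MeI, K2CO3, DMF, rt
Reagents that add atoms: iodomethane, CI
Why: Williamson ether synthesis, the acidic phenol 8 being deprotonated by carbonate and alkylated on oxygen by iodomethane under conditions that leave the aryl bromides and the diaryl ether untouched.

Step 5
Reactants: 9 1‑bromo‑2‑(2,4‑dibromophenoxy)‑3‑methoxybenzene
Product: 10 2‑[3‑bromo‑4‑(2,4‑dibromophenoxy)‑5‑methoxyphenyl]‑4,4,5,5‑tetramethyl‑1,3,2‑dioxaborolane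
Conditions: B2pin2 (1.0 equiv), [Ir(OMe)(cod)]2 (1.5 mol%), dtbpy (3 mol%), THF, 70 °C
Reagents that add atoms: bis(pinacolato)diboron, CC1(C)OB(OC1(C)C)B1OC(C)(C)C(C)(C)O1
Why: Iridium‑catalysed aromatic C–H borylation is controlled by sterics and takes the only C–H bond of 9 without an ortho substituent, C4 of ring A (C3 lies next to OMe, C5 next to Br, and each ring B hydrogen has an ortho bromine or the ether oxygen), while C–Br bonds are tolerated by the iridium boryl catalyst.

Step 6
Reactants: 10 the C4 pinacol boronate
Product: 11 1,5‑dibromo‑2‑(2,4‑dibromophenoxy)‑3‑methoxybenzene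
Conditions: CuBr2 (3 equiv), MeOH/H2O (1:1), 80 °C
Reagents that add atoms: copper dibromide CuBr2, [Cu+2].[Br-].[Br-]
Why: Copper‑mediated bromodeboronation of an aryl pinacol boronate (transmetalation from boron to copper, then C–Br bond formation at the same carbon) is a known ipso replacement that tolerates aryl bromides and ethers, so the bromine lands exactly at C4.

Step 7
Reactants: 11 1,5‑dibromo‑2‑(2,4‑dibromophenoxy)‑3‑methoxybenzene
Product: 12 1,2,3‑tribromo‑4‑(2,4‑dibromophenoxy)‑5‑methoxybenzene (target)
Conditions: NBS (1.05 equiv), (CF3)2CHOH, rt to 40 °C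
Reagents that add atoms: N‑bromosuccinimide, O=C1CCC(=O)N1Br
Why: Electrophilic aromatic bromination directed by the methoxy group to its para position C5, the preference also expected when a 4,6‑dihalo‑2‑methoxyphenol takes up a third halogen at C5; the ortho position C3 is shielded by the in‑plane O‑methyl group, which must point toward C3 because C1 carries the aryloxy group, and ring B is the less activated ring (two bromines, an ether oxygen shared with ring A).

**Compound list**

1 | cyclopent‑2‑en‑1‑one | O=C1C=CCC1 | starting material
2 | 2,3‑epoxycyclopentan‑1‑one (6‑oxabicyclo[3.1.0]hexan‑2‑one), racemic, cis‑fused | O=C1CC[C@H]2O[C@@H]12 | intermediate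
3 | 2,4‑dibromophenol | Oc1ccc(Br)cc1Br | starting material
4 | trans‑2‑(2,4‑dibromophenoxy)‑3‑hydroxycyclopentan‑1‑one, racemic | O=C1CC[C@@H](O)[C@@H]1Oc1ccc(Br)cc1Br | intermediate (not isolated)
5 | 2‑(2,4‑dibromophenoxy)cyclopent‑2‑en‑1‑one | O=C1CCC=C1Oc1ccc(Br)cc1Br | intermediate
6 | bromoform | BrC(Br)Br | starting material
7 | 6,6‑dibromo‑1‑(2,4‑dibromophenoxy)bicyclo[3.1.0]hexan‑2‑one, racemic, cis‑fused | O=C1CC[C@H]2C(Br)(Br)[C@@]12Oc1ccc(Br)cc1Br | intermediate (not isolated)
8 | 3‑bromo‑2‑(2,4‑dibromophenoxy)phenol | Oc1cccc(Br)c1Oc1ccc(Br)cc1Br | intermediate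
9 | 1‑bromo‑2‑(2,4‑dibromophenoxy)‑3‑methoxybenzene | COc1cccc(Br)c1Oc1ccc(Br)cc1Br | intermediate
10 | 2‑[3‑bromo‑4‑(2,4‑dibromophenoxy)‑5‑methoxyphenyl]‑4,4,5,5‑tetramethyl‑1,3,2‑dioxaborolane | COc1cc(B2OC(C)(C)C(C)(C)O2)cc(Br)c1Oc1ccc(Br)cc1Br | intermediate
11 | 1,5‑dibromo‑2‑(2,4‑dibromophenoxy)‑3‑methoxybenzene | COc1cc(Br)cc(Br)c1Oc1ccc(Br)cc1Br | intermediate
12 | 1,2,3‑tribromo‑4‑(2,4‑dibromophenoxy)‑5‑methoxybenzene | COc1cc(Br)c(Br)c(Br)c1Oc1ccc(Br)cc1Br | target

Total step count: 7. Longest linear sequence: 7 steps (1 to 12).

**Steps most likely to fail**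

Step 3. The enone may be deprotonated in competition with bromoform, so that the carbene is taken up by its dienolate and the new carbon ends between C2 and C3. The anion may also add irreversibly to the carbonyl group, the enone may self‑condense under hydroxide, and the carbene may attack the phenoxide as it forms. The fallback uses known chemistry, sets out from 3 and returns at 8, and gives up the ring expansion. SNAr of 3 on 3‑bromo‑2‑fluorobenzaldehyde (K2CO3, DMAc, 120 °C) should give 3‑bromo‑2‑(2,4‑dibromophenoxy)benzaldehyde F1. Baeyer–Villiger (Dakin‑type) oxidation with mCPBA in CH2Cl2, where the oxygen‑substituted aryl group migrates, should give 3‑bromo‑2‑(2,4‑dibromophenoxy)phenyl formate F2. Methanolysis (K2CO3, MeOH, rt) then releases 8.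

Step 2. The epoxy ketone may isomerise under base to the enol of cyclopentane‑1,2‑dione or oligomerise faster than the weakly nucleophilic dibromophenoxide opens it. The fallback sets out from 3 and returns at 5. Alkylation of 3 with 2‑chlorocyclopentan‑1‑one (K2CO3, KI cat., acetone, reflux) should give racemic 2‑(2,4‑dibromophenoxy)cyclopentan‑1‑one F3. Soft enolisation (TMSOTf, Et3N, CH2Cl2, 0 °C) should give the more substituted silyl enol ether, {[2‑(2,4‑dibromophenoxy)cyclopent‑1‑en‑1‑yl]oxy}trimethylsilane F4. Saegusa–Ito oxidation with Pd(OAc)2 (divalent palladium, 1 equiv, MeCN, rt, no phosphine) can eliminate only toward C3, because the palladium‑bearing carbon has no hydrogen, and so returns 5.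

Step 7. Substitution at C5, which lies between two bromines, may be slow enough that bromination at C3, at the free ortho position of ring B, or a second bromination competes. The fallback sets out from 10 and returns at 12; the amine steers the bromination and C4 receives its bromine last.
- Azidodeboronation of 10 (Cu(OAc)2 cat., NaN3, MeOH, 55 °C, air) should give 5‑azido‑1‑bromo‑2‑(2,4‑dibromophenoxy)‑3‑methoxybenzene F5.
- Staudinger reduction (PPh3, THF/H2O, 50 °C) should give 3‑bromo‑4‑(2,4‑dibromophenoxy)‑5‑methoxyaniline F6.
- One equivalent of NBS (MeCN, −20 °C) should brominate C5, ortho to NH2 and para to OMe, in preference to C3 between the two donors and far ahead of ring B, giving 2,3‑dibromo‑4‑(2,4‑dibromophenoxy)‑5‑methoxyaniline F7.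
- Diazotisation (NaNO2, 48% HBr, AcOH, 0 °C) should give 2,3‑dibromo‑4‑(2,4‑dibromophenoxy)‑5‑methoxybenzenediazonium bromide F8, and the Sandmeyer reaction with CuBr (monovalent copper, 60 °C) then gives 12.

**Further compounds**

F1 | step 3 | 3‑bromo‑2‑(2,4‑dibromophenoxy)benzaldehyde | O=Cc1cccc(Br)c1Oc1ccc(Br)cc1Br
F2 | step 3 | 3‑bromo‑2‑(2,4‑dibromophenoxy)phenyl formate | O=COc1cccc(Br)c1Oc1ccc(Br)cc1Br
F3 | step 2 | 2‑(2,4‑dibromophenoxy)cyclopentan‑1‑one, racemic | O=C1CCCC1Oc1ccc(Br)cc1Br
F4 | step 2 | {[2‑(2,4‑dibromophenoxy)cyclopent‑1‑en‑1‑yl]oxy}trimethylsilane | C[Si](C)(C)OC1=C(Oc2ccc(Br)cc2Br)CCC1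
F5 | step 7 | 5‑azido‑1‑bromo‑2‑(2,4‑dibromophenoxy)‑3‑methoxybenzene | COc1cc(N=[N+]=[N-])cc(Br)c1Oc1ccc(Br)cc1Br
F6 | step 7 | 3‑bromo‑4‑(2,4‑dibromophenoxy)‑5‑methoxyaniline | COc1cc(N)cc(Br)c1Oc1ccc(Br)cc1Br
F7 | step 7 | 2,3‑dibromo‑4‑(2,4‑dibromophenoxy)‑5‑methoxyaniline | COc1cc(N)c(Br)c(Br)c1Oc1ccc(Br)cc1Br
F8 | step 7 | 2,3‑dibromo‑4‑(2,4‑dibromophenoxy)‑5‑methoxybenzenediazonium bromide | COc1cc([N+]#N)c(Br)c(Br)c1Oc1ccc(Br)cc1Br.[Br-]
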